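## Analysis of the target

The target is a 3,8''-linked biflavonoid. A 5,7,4'-trihydroxyflavanone (rings A, C and B) is joined through C3 of ring C to C8'' of a luteolin-type flavone, whose 7''-oxygen carries a hydrogen sulfate while the six other phenols are free. There are two stereocentres, C2 (R) and C3 (S), adjacent in ring C and trans, so the 4-hydroxyphenyl and flavonyl groups are both equatorial. C3 lies α to the C4 ketone and can epimerise, so trans is the thermodynamic arrangement and only C2 needs absolute control; rotation about C3–C8'' is hindered, but no axial configuration is specified. Three points are sensitive: ring C opens by retro-oxa-Michael reaction under base and then loses C2; the aryl sulfate monoester does not survive acid and must come in at the end; and the 7''-OH sits ortho to the C3–C4(=O) unit and can condense with the ketone under forcing acid. The synthesis is hard because of the C3(sp3)–C8''(aryl) bond, flanked on the flavone by O7'' and O1'', and because O7'' has to be singled out among seven phenolic oxygens. The strategy rests on one feature: ring C without ring A is a 2,3-diaryl-2,3-dihydro-4-pyranone. O1 and C2 come from an aryl aldehyde; C3, C4, C4a and C8a come from a 1-methoxy-3-silyloxybutadiene that already carries the flavone on its terminal carbon; the C4a=C8a enone left after the annulation is where ring A is grown.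

## Retrosynthetic reasoning

Sulfate and protecting groups. Target 25 is traced to the sodium sulfate 24, in which all other phenolic oxygens except the chelated 5-OH are masked as three benzyl ethers and a diphenylmethylene ketal. These fall to hydrogenolysis, which an aryl sulfate salt tolerates. Cutting O7''–S leads to phenol 23. Its only other free phenol is the 5-OH, hydrogen-bonded to the C4 ketone and inert to sulfation, so the forward step needs no further selectivity.

Differentiation of the phenols. The 7''-OH of 23 is uncovered from the methoxymethyl ether 22, and the ring A benzyl ether of 22 is traced back to diol 21. The forward benzylation must distinguish the two ring A phenols and must avoid base; a Mitsunobu reaction on the non-chelated 7-OH does both.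

Ring A. Cutting C4a–C5 and C8–C8a takes 21 back to the sulfinyl enone 16 and the 1,3-dioxygenated diene 18. These are the two bonds a Diels–Alder reaction makes. The nucleophilic terminus of 18 must join C8a, so the 5- and 7-oxygens land in the right places, and the sulfinyl group supplies the oxidation level for aromatisation by syn-elimination. Enone 16 comes from 14 by sulfenylation at C4a (15) and oxidation; 18 comes from ester 17.

Ring C (key disconnection). Ring C of 14 is cut at O1–C8a and C2–C3, giving diene 11 and aldehyde 12. The cut is not placed at C3–C8'': a bond between a secondary carbon α to a ketone and an arene carbon with two ortho oxygen substituents has no reliable forward reaction. In 11 that bond already exists. Both new bonds form in one catalysed [4+2] process in which a chiral Lewis acid chooses the aldehyde face and so fixes C2; C3 follows by equilibration.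

The diene. Diene 11 is the silyl dienol ether of ketone 10, whose only enolisable position is the benzylic CH2. The β-methoxy enone of 10 is cut at its C–O bond (conjugate addition to ynone 9), and 9 is cut between the carbonyl carbon and the alkyne (alkynol 8 from aldehyde 7). The four-carbon chain is thus built from a two-carbon stub by additions the flavone tolerates.

The C8'' side chain. Aldehyde 7 is the cleavage product of the allyl group of 6. The C8''–CH2 bond is cut by a retro-Claisen step: 5, the unprotected form of 6, arises from the 7-O-allyl ether 4. The rearrangement makes the hindered aryl–carbon bond intramolecularly and releases O7'' as the one free phenol, which is then marked with the methoxymethyl group.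

The flavone. Compound 4 is reached from luteolin 1 by three protections that follow the reactivity order of its oxygens: catechol (ketal 2), 7-OH (allyl ether 3), chelated 5-OH (benzyl ether 4). The flavone skeleton is bought, not built.

## Alternatives that were turned down

Alternative 1: Ring A is disconnected at O1–C8a and C4–C4a and attached as an aryne. In the forward step, 3,5-bis(benzyloxy)benzyne A3 is generated with fluoride in the presence of the carboxylate of the α-(flavon-8-yl)cinnamic acid A2. The carboxylate oxygen should attack the aryne carbon remote from the flanking benzyloxy group, the acyl group should pass to the aryl anion, and the 2'-hydroxy-α-arylchalcone A1 should result.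
- For it: ring A arrives whole and with built-in regiochemistry in one step, against three steps here (12, 13 and 15). On step economy for ring A this alternative is clearly stronger.
- Against it: the key step closes no ring and sets no stereocentre. C2 and C3 would have to arise in a later oxa-Michael closure of A1, an enone whose β-carbon is shielded by the twisted flavone and whose α-position is substituted, so catalytic asymmetric chalcone cyclisations have little to hold on to. That closure is reversible under the basic conditions that promote it, so C2 has no lasting control element. The acyl transfer also runs through a strained four-membered arrangement and competes with protonation of the aryl anion to a simple aryl ester.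
- Comparison: the chosen strategy spends more steps on ring A, but C2 is fixed by a catalyst in the step that forms ring C, and ring C is never formed or re-formed under base.

Alternative 2: The flavone pyranone ring is disconnected at C4a''–C4'', C4''–C3'' and O1''–C2'' and built last. In the forward step the iodophenol A5, carbon monoxide A7 and the alkyne A6 are joined under palladium catalysis in a secondary amine; carbonylative coupling is followed by addition of the neighbouring phenol to the triple bond, which gives A4.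
- For it: the assembly is convergent, no Lewis-basic flavone is carried through the early steps, and the 7''-OH emerges free, so the sulfation site needs no protecting group. On that point it is stronger, saving the methoxymethyl on/off pair of this route.
- Against it: it does not say how the C3–aryl bond and the two stereocentres of A5 are made, which is the hard part of the target. A5 is an α-(2,6-dihydroxyaryl) ketone in which either phenol can add to C4 and dehydrate to a benzofuran. The finished, base-labile 3-arylflavanone must survive an amine at carbonylation temperature, where retro-oxa-Michael opening erases C2. The iodide is electron-rich and flanked by two oxygen substituents, so oxidative addition is slow, and five-membered closure to an aurone competes.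
- Comparison: the chosen strategy builds the flavanone on the flavone, so the crowded C3–C8'' bond exists from the start and the finished flavanone never meets base.

Alternative 3: Ring C is disconnected at C2–C3. In the forward step a chiral dirhodium carboxylate decomposes the diazo ketone A9; the carbene at C3 inserts into a benzylic C–H bond of the neighbouring 4-benzyloxybenzyl ether and gives A8.
- For it: ring C and both stereocentres come from one catalyst-controlled step. The ring A precursor carries three identical ether groups, so there is no regiochemistry. The C–H bond is activated (benzylic and α to oxygen). The route would be several steps shorter than the one chosen; on step economy it is stronger.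
- Against it: the insertion must be 1,6, while the ether oxygen sits five atoms from the carbene. Oxonium ylide formation followed by a [1,2]-benzyl shift to a five-membered coumaranone is the usual fate of ortho-alkoxyaryl diazo ketones. The carbene is flanked by a 2,6-disubstituted aryl ketone and a di-ortho-substituted flavonyl group, so both the diazo transfer and the insertion are hindered. A masked sulfate must be carried through carbene chemistry.
- Comparison: in the chosen strategy the six-membered ring is inherent in the [4+2] topology and has no five-membered competitor; the price is that ring A is added afterwards.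

Key step: step 11

Remark on the chemistry: the target is drawn as the free hydrogen sulfate; the monoester is carried as its sodium salt and protonated only in the last operation.

Abbreviation used in names: Fl = 5-(benzyloxy)-2-(2,2-diphenyl-1,3-benzodioxol-5-yl)-7-(methoxymethoxy)-4-oxo-4H-chromen-8-yl, the protected flavone bonded through C8''.

## Route

Step 1
Reactants: 1 luteolin, 2-(3,4-dihydroxyphenyl)-5,7-dihydroxy-4H-chromen-4-one
Product: 2 2-(2,2-diphenyl-1,3-benzodioxol-5-yl)-5,7-dihydroxy-4H-chromen-4-one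
Conditions: Ph2CCl2 (1.5 equiv), Ph2O, 175 °C, 30 min
Reagents that add atoms: dichlorodiphenylmethane, ClC(Cl)(c1ccccc1)c1ccccc1
Why: Only the catechol can form a five-membered cyclic ketal by double substitution on the gem-dichloride; the 5- and 7-hydroxyls have no neighbouring hydroxyl and stay free.

Step 2
Reactants: 2 2-(2,2-diphenyl-1,3-benzodioxol-5-yl)-5,7-dihydroxy-4H-chromen-4-one
Product: 3 7-(allyloxy)-2-(2,2-diphenyl-1,3-benzodioxol-5-yl)-5-hydroxy-4H-chromen-4-one
Conditions: allyl bromide (1.1 equiv), K2CO3 (1.2 equiv), DMF, rt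
Reagents that add atoms: allyl bromide, C=CCBr
Why: Williamson etherification at the 7-OH, the most acidic phenol; the 5-OH is held in a hydrogen bond to the C4'' carbonyl and should not react with a slight excess of reagent.

Step 3
Reactants: 3 7-(allyloxy)-2-(2,2-diphenyl-1,3-benzodioxol-5-yl)-5-hydroxy-4H-chromen-4-one
Product: 4 7-(allyloxy)-5-(benzyloxy)-2-(2,2-diphenyl-1,3-benzodioxol-5-yl)-4H-chromen-4-one
Conditions: BnBr (1.5 equiv), K2CO3 (3 equiv), Bu4NI (cat.), DMF, 70 °C
Reagents that add atoms: benzyl bromide, BrCc1ccccc1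
Why: Williamson etherification of the chelated 5-OH under more forcing conditions. It removes the acidic chelate before the organometallic and Lewis acid steps and removes the bond fixation that could steer the allyl group to C6'' in step 4.

Step 4
Reactants: 4 7-(allyloxy)-5-(benzyloxy)-2-(2,2-diphenyl-1,3-benzodioxol-5-yl)-4H-chromen-4-one
Product: 5 8-allyl-5-(benzyloxy)-2-(2,2-diphenyl-1,3-benzodioxol-5-yl)-7-hydroxy-4H-chromen-4-one
Conditions: PhNEt2, 200 °C, argon, sealed tube
Reagents that add atoms: none
Why: Aromatic Claisen rearrangement ([3,3]-sigmatropic shift, then tautomerisation). In 7-allyloxychromones the C7–C8 bond has the higher double-bond character, so migration to C8'' is expected, and the freed 7''-OH marks the future sulfate position.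

Step 5
Reactants: 5 8-allyl-5-(benzyloxy)-2-(2,2-diphenyl-1,3-benzodioxol-5-yl)-7-hydroxy-4H-chromen-4-one
Product: 6 8-allyl-5-(benzyloxy)-2-(2,2-diphenyl-1,3-benzodioxol-5-yl)-7-(methoxymethoxy)-4H-chromen-4-one
Conditions: MeOCH2Cl (2 equiv), iPr2NEt (3 equiv), CH2Cl2, 0 °C to rt
Reagents that add atoms: chloromethyl methyl ether, COCCl
Why: O-alkylation to the methoxymethyl ether, which is orthogonal to benzyl and small enough not to shield C8''. It must be in place before step 6, because a free ortho-hydroxyl would add to the aldehyde and end as a furan.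

Step 6
Reactants: 6 8-allyl-5-(benzyloxy)-2-(2,2-diphenyl-1,3-benzodioxol-5-yl)-7-(methoxymethoxy)-4H-chromen-4-one
Product: 7 2-Fl-acetaldehyde
Conditions: OsO4 (2 mol%), NaIO4 (4 equiv), 2,6-lutidine (2 equiv), dioxane–H2O (3:1), rt
Reagents that add atoms: osmium tetroxide, O=[Os](=O)(=O)=O; sodium periodate (terminal source of the aldehyde oxygen, delivered through OsO4), [Na+].[O-]I(=O)(=O)=O
Why: Lemieux–Johnson cleavage, i.e. dihydroxylation of the terminal alkene and glycol cleavage by periodate. The flavone C2''=C3'' bond is an electron-poor vinylogous ester alkene and should be left alone.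

Step 7
Reactants: 7 2-Fl-acetaldehyde
Product: 8 1-Fl-but-3-yn-2-ol (racemic)
Conditions: HC≡CMgBr (0.5 M in THF, 3 equiv), THF, −78 to −40 °C; NH4Cl (aq)
Reagents that add atoms: ethynylmagnesium bromide, C#C[Mg]Br
Why: 1,2-Addition of the alkynyl Grignard reagent to the aldehyde, which at low temperature is far more electrophilic than the flavone carbonyl. The new carbinol centre is racemic and is destroyed in step 8.

Step 8
Reactants: 8 1-Fl-but-3-yn-2-ol
Product: 9 1-Fl-but-3-yn-2-one
Conditions: Dess–Martin periodinane (1.3 equiv), NaHCO3, CH2Cl2, 0 °C to rt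
Reagents that add atoms: none
Why: Dess–Martin oxidation of the propargylic alcohol to the ynone under buffered, non-basic conditions that spare the acidic benzylic CH2.

Step 9
Reactants: 9 1-Fl-but-3-yn-2-one
Product: 10 (E)-4-methoxy-1-Fl-but-3-en-2-one
Conditions: MeOH (10 equiv), DABCO (10 mol%), CH2Cl2, 0 °C
Reagents that add atoms: methanol, CO
Why: Amine-catalysed conjugate addition of methanol to the terminal ynone; equilibration of the adduct should give the E β-methoxy enone.

Step 10
Reactants: 10 (E)-4-methoxy-1-Fl-but-3-en-2-one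
Product: 11 (1E,3Z)-1-methoxy-3-(trimethylsilyloxy)-4-Fl-buta-1,3-diene
Conditions: LiN(SiMe3)2 (1.15 equiv), Me3SiCl (1.5 equiv), THF, −78 °C; pentane, filtration under argon, used crude
Reagents that add atoms: chlorotrimethylsilane, C[Si](C)(C)Cl
Why: The ketone can be deprotonated only at the benzylic CH2, since its other side is vinylic; O-silylation of the aryl-conjugated enolate gives the 3Z silyl dienol ether. The amide base is too weak and too hindered to attack the flavone.

Step 11
Reactants: 11 (1E,3Z)-1-methoxy-3-(trimethylsilyloxy)-4-Fl-buta-1,3-diene; 12 4-(benzyloxy)benzaldehyde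
Product: 14 (2R,3S)-2-[4-(benzyloxy)phenyl]-3-Fl-2,3-dihydro-4H-pyran-4-one, via silyl aldol adduct 13 (not isolated)
Conditions: 12 (1.5 equiv), Ti(OiPr)4 (20 mol%), (R)-BINOL (40 mol%), 4 Å MS, CH2Cl2, −20 °C to rt; then CF3CO2H (2 equiv), CH2Cl2, 0 °C; NaHCO3 (aq)
Reagents that add atoms: none
Why: The catalyst formed from Ti(OiPr)4 and (R)-BINOL binds the aldehyde of 12, and the silyl enol ether carbon C4 of 11 (the future C3) attacks the exposed face in a Mukaiyama aldol step that forms C2–C3 and gives 13 with silyl transfer; the closest known reaction type is the BINOL/Ti(OiPr)4-catalysed formal hetero-Diels–Alder reaction of 1-methoxy-3-silyloxydienes, 4-substituted ones included, with aromatic aldehydes. Trifluoroacetic acid then frees the carbinol oxygen, which adds to the methoxy-bearing carbon of the β-methoxy enone and expels methanol, so ring C closes by a 6-endo-trig oxa-Michael addition–elimination that forms O1–C8a (overall a [4+2] annulation; a concerted cycloaddition followed by loss of methanol would give the same product). C2 is controlled by the catalyst: (R)-BINOL is chosen because, by analogy with the unsubstituted diene and aryl aldehydes, it is the ligand expected to give 2R. C3 is not fixed kinetically; it is α to the ketone and carries an aryl group, so under the acid it equilibrates through the enol to the trans isomer with both aryl groups pseudo-equatorial, which is 3S. The step needs site selectivity, secured because only C4 of 11 is nucleophilic, and chemoselectivity, secured because the flavone carbonyl is a vinylogous ester and far less electrophilic than the Lewis acid-bound aldehyde. Base is avoided throughout, since it would open ring C by β-elimination of O1 and erase C2. Because the flavone already sits on the nucleophilic carbon, the congested C3–C8'' bond does not have to be made in this step.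

Step 12
Reactants: 14 (2R,3S)-2-[4-(benzyloxy)phenyl]-3-Fl-2,3-dihydro-4H-pyran-4-one
Product: 15 (2R,3S)-2-[4-(benzyloxy)phenyl]-3-Fl-5-(phenylthio)-2,3-dihydro-4H-pyran-4-one
Conditions: PhSCl (1.1 equiv), pyridine (2 equiv), CH2Cl2, −78 to 0 °C
Reagents that add atoms: benzenesulfenyl chloride, ClSc1ccccc1
Why: Electrophilic sulfenylation at C5 (C4a of the future flavanone), the nucleophilic α-carbon of the vinylogous ester, followed by loss of HCl to pyridine; this is the site at which dihydropyranones are halogenated. The buffered medium is not basic enough to disturb C2 or C3.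

Step 13
Reactants: 15 (2R,3S)-2-[4-(benzyloxy)phenyl]-3-Fl-5-(phenylthio)-2,3-dihydro-4H-pyran-4-one
Product: 16 (2R,3S)-2-[4-(benzyloxy)phenyl]-3-Fl-5-(phenylsulfinyl)-2,3-dihydro-4H-pyran-4-one (mixture at sulfur)
Conditions: mCPBA (1.0 equiv), CH2Cl2, −78 °C; NaHCO3 (aq)
Reagents that add atoms: 3-chloroperbenzoic acid, OOC(=O)c1cccc(Cl)c1
Why: One equivalent of peracid at low temperature oxidises the sulfide to the sulfoxide and should stop there; the push–pull alkene is not epoxidised. The configuration at sulfur is irrelevant because sulfur is lost in step 15.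

Step 14
Reactants: 17 methyl 3-(trimethylsilyloxy)but-2-enoate
Product: 18 1-methoxy-1,3-bis(trimethylsilyloxy)buta-1,3-diene
Conditions: LiN(iPr)2 (1.1 equiv), THF, −78 °C; Me3SiCl (1.2 equiv), −78 °C to rt; filtration under argon, distillation
Reagents that add atoms: chlorotrimethylsilane, C[Si](C)(C)Cl
Why: γ-Deprotonation of the silyl enol ether of methyl acetoacetate and O-silylation of the ester dienolate, the standard preparation of this 1,3-bis(silyloxy)diene.

Step 15
Reactants: 16 (2R,3S)-2-[4-(benzyloxy)phenyl]-3-Fl-5-(phenylsulfinyl)-2,3-dihydro-4H-pyran-4-one; 18 1-methoxy-1,3-bis(trimethylsilyloxy)buta-1,3-diene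
Product: 21 (2R,3S)-2-[4-(benzyloxy)phenyl]-3-Fl-5,7-dihydroxychroman-4-one, via cycloadduct 19 (not isolated), via bis(trimethylsilyl) ether 20 (not isolated)
Conditions: 18 (4 equiv), toluene, 90 °C, sealed tube; then 1 M HCl, THF, 0 °C, 10 min
Reagents that add atoms: none
Why: Diels–Alder reaction of an α-sulfinyl enone with an electron-rich diene: the CH2 terminus of 18 bonds to C8a, which is β to both the ketone and the sulfoxide, and the ketene acetal carbon bonds to C4a, so the oxygens arrive at C5 and C7. In adduct 19 the sulfinyl group and H8a are cis, so thermal syn-elimination of the sulfenic acid and loss of methanol should aromatise ring A to 20, whose silyl ethers are hydrolysed on work-up. C2 is not involved and C3 stays trans under the neutral to weakly acidic conditions.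

Step 16
Reactants: 21 (2R,3S)-2-[4-(benzyloxy)phenyl]-3-Fl-5,7-dihydroxychroman-4-one
Product: 22 (2R,3S)-7-(benzyloxy)-2-[4-(benzyloxy)phenyl]-3-Fl-5-hydroxychroman-4-one
Conditions: BnOH (1.1 equiv), PPh3 (1.2 equiv), DIAD (1.2 equiv), THF, 0 °C to rt
Reagents that add atoms: benzyl alcohol, OCc1ccccc1
Why: Mitsunobu etherification alkylates the acidic, unhindered 7-OH and not the chelated 5-OH. No base stronger than the betaine is present, which protects ring C against retro-oxa-Michael opening.

Step 17
Reactants: 22 (2R,3S)-7-(benzyloxy)-2-[4-(benzyloxy)phenyl]-3-Fl-5-hydroxychroman-4-one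
Product: 23 (2R,3S)-7-(benzyloxy)-2-[4-(benzyloxy)phenyl]-3-[5-(benzyloxy)-2-(2,2-diphenyl-1,3-benzodioxol-5-yl)-7-hydroxy-4-oxo-4H-chromen-8-yl]-5-hydroxychroman-4-one
Conditions: HCl (2 M) in MeOH–THF (1:1), 35 °C, monitored
Reagents that add atoms: none
Why: Acid-catalysed acetal exchange removes the phenolic methoxymethyl group; the benzyl ethers and the flavanone tolerate mild acid, and the diphenylmethylene ketal, which needs hot aqueous acid for cleavage, should survive if the reaction is stopped at conversion. The temperature is kept low so that the freed 7''-OH does not condense with the chelated C4 ketone.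

Step 18
Reactants: 23 (2R,3S)-7-(benzyloxy)-2-[4-(benzyloxy)phenyl]-3-[5-(benzyloxy)-2-(2,2-diphenyl-1,3-benzodioxol-5-yl)-7-hydroxy-4-oxo-4H-chromen-8-yl]-5-hydroxychroman-4-one
Product: 24 sodium 5-(benzyloxy)-8-[(2R,3S)-7-(benzyloxy)-2-[4-(benzyloxy)phenyl]-5-hydroxy-4-oxochroman-3-yl]-2-(2,2-diphenyl-1,3-benzodioxol-5-yl)-4-oxo-4H-chromen-7-yl sulfate
Conditions: SO3·pyridine (5 equiv), pyridine, 40 °C; then NaHCO3 (aq)
Reagents that add atoms: sulfur trioxide–pyridine complex, [O-]S(=O)(=O)[n+]1ccccc1; sodium hydrogencarbonate, [Na+].OC([O-])=O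
Why: O-Sulfonation at the only non-chelated phenol; the 5-OH hydrogen-bonded to C4=O is inert under these conditions. Isolation as the sodium salt keeps the monoester from acid hydrolysis.

Step 19
Reactants: 24 sodium 5-(benzyloxy)-8-[(2R,3S)-7-(benzyloxy)-2-[4-(benzyloxy)phenyl]-5-hydroxy-4-oxochroman-3-yl]-2-(2,2-diphenyl-1,3-benzodioxol-5-yl)-4-oxo-4H-chromen-7-yl sulfate
Product: 25 2-(3,4-dihydroxyphenyl)-5-hydroxy-8-[(2R,3S)-5,7-dihydroxy-2-(4-hydroxyphenyl)-4-oxochroman-3-yl]-4-oxo-4H-chromen-7-yl hydrogen sulfate (target)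
Conditions: H2 (1 atm), Pd(OH)2/C, THF–MeOH (1:1), rt; then HCl (1.0 equiv, 0.05 M aq), 0 °C; Sephadex LH-20 (MeOH)
Reagents that add atoms: none
Why: Hydrogenolysis cleaves the three benzyl ethers and both benzylic C–O bonds of the diphenylmethylene ketal, while aryl sulfate salts are stable to H2 over palladium. One equivalent of acid then gives the hydrogen sulfate; no stereocentre is touched.

## Compound list

1 | luteolin, 2-(3,4-dihydroxyphenyl)-5,7-dihydroxy-4H-chromen-4-one | O=c1cc(-c2ccc(O)c(O)c2)oc2cc(O)cc(O)c12 | starting material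
2 | 2-(2,2-diphenyl-1,3-benzodioxol-5-yl)-5,7-dihydroxy-4H-chromen-4-one | O=c1cc(-c2ccc3OC(c4ccccc4)(c4ccccc4)Oc3c2)oc2cc(O)cc(O)c12 | intermediate
3 | 7-(allyloxy)-2-(2,2-diphenyl-1,3-benzodioxol-5-yl)-5-hydroxy-4H-chromen-4-one | O=c1cc(-c2ccc3OC(c4ccccc4)(c4ccccc4)Oc3c2)oc2cc(OCC=C)cc(O)c12 | intermediate
4 | 7-(allyloxy)-5-(benzyloxy)-2-(2,2-diphenyl-1,3-benzodioxol-5-yl)-4H-chromen-4-one | O=c1cc(-c2ccc3OC(c4ccccc4)(c4ccccc4)Oc3c2)oc2cc(OCC=C)cc(OCc3ccccc3)c12 | intermediate
5 | 8-allyl-5-(benzyloxy)-2-(2,2-diphenyl-1,3-benzodioxol-5-yl)-7-hydroxy-4H-chromen-4-one | O=c1cc(-c2ccc3OC(c4ccccc4)(c4ccccc4)Oc3c2)oc2c(CC=C)c(O)cc(OCc3ccccc3)c12 | intermediate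
6 | 8-allyl-5-(benzyloxy)-2-(2,2-diphenyl-1,3-benzodioxol-5-yl)-7-(methoxymethoxy)-4H-chromen-4-one | O=c1cc(-c2ccc3OC(c4ccccc4)(c4ccccc4)Oc3c2)oc2c(CC=C)c(OCOC)cc(OCc3ccccc3)c12 | intermediate
7 | 2-Fl-acetaldehyde | O=CCc1c(OCOC)cc(OCc2ccccc2)c2c(=O)cc(-c3ccc4OC(c5ccccc5)(c5ccccc5)Oc4c3)oc12 | intermediate
8 | 1-Fl-but-3-yn-2-ol (racemic) | C#CC(O)Cc1c(OCOC)cc(OCc2ccccc2)c2c(=O)cc(-c3ccc4OC(c5ccccc5)(c5ccccc5)Oc4c3)oc12 | intermediate
9 | 1-Fl-but-3-yn-2-one | C#CC(=O)Cc1c(OCOC)cc(OCc2ccccc2)c2c(=O)cc(-c3ccc4OC(c5ccccc5)(c5ccccc5)Oc4c3)oc12 | intermediate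
10 | (E)-4-methoxy-1-Fl-but-3-en-2-one | CO/C=C/C(=O)Cc1c(OCOC)cc(OCc2ccccc2)c2c(=O)cc(-c3ccc4OC(c5ccccc5)(c5ccccc5)Oc4c3)oc12 | intermediate
11 | (1E,3Z)-1-methoxy-3-(trimethylsilyloxy)-4-Fl-buta-1,3-diene | CO/C=C/C(O[Si](C)(C)C)=C/c1c(OCOC)cc(OCc2ccccc2)c2c(=O)cc(-c3ccc4OC(c5ccccc5)(c5ccccc5)Oc4c3)oc12 | intermediate
12 | 4-(benzyloxy)benzaldehyde | O=Cc1ccc(OCc2ccccc2)cc1 | starting material
13 | (E)-(5R)-5-[4-(benzyloxy)phenyl]-4-Fl-1-methoxy-5-(trimethylsilyloxy)pent-1-en-3-one (C4 epimers) | CO/C=C/C(=O)C([C@@H](O[Si](C)(C)C)c1ccc(OCc2ccccc2)cc1)c1c(OCOC)cc(OCc2ccccc2)c2c(=O)cc(-c3ccc4OC(c5ccccc5)(c5ccccc5)Oc4c3)oc12 | intermediate (not isolated)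
14 | (2R,3S)-2-[4-(benzyloxy)phenyl]-3-Fl-2,3-dihydro-4H-pyran-4-one | O=C1C=CO[C@@H](c2ccc(OCc3ccccc3)cc2)[C@@H]1c1c(OCOC)cc(OCc2ccccc2)c2c(=O)cc(-c3ccc4OC(c5ccccc5)(c5ccccc5)Oc4c3)oc12 | intermediate
15 | (2R,3S)-2-[4-(benzyloxy)phenyl]-3-Fl-5-(phenylthio)-2,3-dihydro-4H-pyran-4-one | O=C1C(Sc2ccccc2)=CO[C@@H](c2ccc(OCc3ccccc3)cc2)[C@@H]1c1c(OCOC)cc(OCc2ccccc2)c2c(=O)cc(-c3ccc4OC(c5ccccc5)(c5ccccc5)Oc4c3)oc12 | intermediate
16 | (2R,3S)-2-[4-(benzyloxy)phenyl]-3-Fl-5-(phenylsulfinyl)-2,3-dihydro-4H-pyran-4-one (mixture at sulfur) | O=C1C(S(=O)c2ccccc2)=CO[C@@H](c2ccc(OCc3ccccc3)cc2)[C@@H]1c1c(OCOC)cc(OCc2ccccc2)c2c(=O)cc(-c3ccc4OC(c5ccccc5)(c5ccccc5)Oc4c3)oc12 | intermediate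
17 | methyl 3-(trimethylsilyloxy)but-2-enoate | COC(=O)C=C(C)O[Si](C)(C)C | starting material
18 | 1-methoxy-1,3-bis(trimethylsilyloxy)buta-1,3-diene | COC(O[Si](C)(C)C)=CC(=C)O[Si](C)(C)C | intermediate
19 | (2R,3S)-2-[4-(benzyloxy)phenyl]-3-Fl-5-methoxy-4a-(phenylsulfinyl)-5,7-bis(trimethylsilyloxy)-2,3,4a,5,8,8a-hexahydro-4H-chromen-4-one (mixture at C4a, C5, C8a and sulfur) | O=C1C2(S(=O)c3ccccc3)C(OC)(O[Si](C)(C)C)C=C(O[Si](C)(C)C)CC2O[C@@H](c2ccc(OCc3ccccc3)cc2)[C@@H]1c1c(OCOC)cc(OCc2ccccc2)c2c(=O)cc(-c3ccc4OC(c5ccccc5)(c5ccccc5)Oc4c3)oc12 | intermediate (not isolated)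
20 | (2R,3S)-2-[4-(benzyloxy)phenyl]-3-Fl-5,7-bis(trimethylsilyloxy)chroman-4-one | O=C1c2c(O[Si](C)(C)C)cc(O[Si](C)(C)C)cc2O[C@@H](c2ccc(OCc3ccccc3)cc2)[C@@H]1c1c(OCOC)cc(OCc2ccccc2)c2c(=O)cc(-c3ccc4OC(c5ccccc5)(c5ccccc5)Oc4c3)oc12 | intermediate (not isolated)
21 | (2R,3S)-2-[4-(benzyloxy)phenyl]-3-Fl-5,7-dihydroxychroman-4-one | O=C1c2c(O)cc(O)cc2O[C@@H](c2ccc(OCc3ccccc3)cc2)[C@@H]1c1c(OCOC)cc(OCc2ccccc2)c2c(=O)cc(-c3ccc4OC(c5ccccc5)(c5ccccc5)Oc4c3)oc12 | intermediate
22 | (2R,3S)-7-(benzyloxy)-2-[4-(benzyloxy)phenyl]-3-Fl-5-hydroxychroman-4-one | O=C1c2c(O)cc(OCc3ccccc3)cc2O[C@@H](c2ccc(OCc3ccccc3)cc2)[C@@H]1c1c(OCOC)cc(OCc2ccccc2)c2c(=O)cc(-c3ccc4OC(c5ccccc5)(c5ccccc5)Oc4c3)oc12 | intermediate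
23 | (2R,3S)-7-(benzyloxy)-2-[4-(benzyloxy)phenyl]-3-[5-(benzyloxy)-2-(2,2-diphenyl-1,3-benzodioxol-5-yl)-7-hydroxy-4-oxo-4H-chromen-8-yl]-5-hydroxychroman-4-one | O=C1c2c(O)cc(OCc3ccccc3)cc2O[C@@H](c2ccc(OCc3ccccc3)cc2)[C@@H]1c1c(O)cc(OCc2ccccc2)c2c(=O)cc(-c3ccc4OC(c5ccccc5)(c5ccccc5)Oc4c3)oc12 | intermediate
24 | sodium 5-(benzyloxy)-8-[(2R,3S)-7-(benzyloxy)-2-[4-(benzyloxy)phenyl]-5-hydroxy-4-oxochroman-3-yl]-2-(2,2-diphenyl-1,3-benzodioxol-5-yl)-4-oxo-4H-chromen-7-yl sulfate | O=C1c2c(O)cc(OCc3ccccc3)cc2O[C@@H](c2ccc(OCc3ccccc3)cc2)[C@@H]1c1c(OS(=O)(=O)[O-])cc(OCc2ccccc2)c2c(=O)cc(-c3ccc4OC(c5ccccc5)(c5ccccc5)Oc4c3)oc12.[Na+] | intermediate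
25 | 2-(3,4-dihydroxyphenyl)-5-hydroxy-8-[(2R,3S)-5,7-dihydroxy-2-(4-hydroxyphenyl)-4-oxochroman-3-yl]-4-oxo-4H-chromen-7-yl hydrogen sulfate | O=C1c2c(O)cc(O)cc2O[C@@H](c2ccc(O)cc2)[C@@H]1c1c(OS(=O)(=O)O)cc(O)c2c(=O)cc(-c3ccc(O)c(O)c3)oc12 | target

## Step count and least certain steps

Total: 19 steps. Longest linear sequence: 18 steps (steps 1–13 and 15–19); diene 18 is made in one step off the main line.

Step 11 (key step). The nucleophilic carbon of 11 is shielded by a flavonyl group with two ortho substituents, and the flavone carbonyl and the ether oxygens compete with the aldehyde for titanium. Turnover may therefore stall, leaving protodesilylation of 11 back to 10 as the main process. Where the catalysed path is slow, an uncatalysed or silyl-cation-mediated background addition would erode the enantioselectivity. The sense of induction is assigned by analogy and must be confirmed; if it is reversed with this diene, (S)-BINOL is used. Fallback: set out from ketone 10 and form the C2–C3 bond by a reagent-controlled aldol reaction. A diisopinocampheylboron triflate-mediated aldol reaction of 10 with 12 (iPr2NEt; the reagent enantiomer that gives the 5R carbinol) gives (E)-(5R)-5-[4-(benzyloxy)phenyl]-4-Fl-5-hydroxy-1-methoxypent-1-en-3-one F1. Treatment of F1 with CF3CO2H closes ring C with loss of methanol and equilibrates C3, returning to 14.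

Step 15. The push–pull alkene of 16 is a weak dienophile, so diene 18 may decompose or be desilylated by the sulfenic acid before cycloaddition. If the addition runs stepwise, the intermediate can lose O1 by β-elimination and open ring C. Fallback: set out from 14 without the sulfoxide. Me3SiOTf-promoted conjugate addition of 18 at C8a gives the ring silyl enol ether methyl 4-[6-(4-benzyloxyphenyl)-5-Fl-4-(trimethylsilyloxy)-5,6-dihydro-2H-pyran-2-yl]-3-oxobutanoate F2 (side chain as the β-keto ester after mild work-up), which is oxidised crude with Pd(OAc)2 (Saegusa–Ito) to methyl 4-[(2R,3S)-2-(4-benzyloxyphenyl)-3-Fl-4-oxo-3,4-dihydro-2H-pyran-6-yl]-3-oxobutanoate F3. Heating F3 in toluene should bring about thermal loss of methanol from the β-keto ester with C-acylation of the nucleophilic C4a, and enolisation then gives 21.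

Step 12. Sulfenylation may also occur at other electron-rich positions (C6'' of the flavone, or the flavone C3''), and the hydrogen chloride formed may cleave the methoxymethyl ether if the buffering is insufficient. Fallback: from 14, α-iodination with I2 and pyridine, established for cyclic enones and dihydropyranones, gives (2R,3S)-2-[4-(benzyloxy)phenyl]-3-Fl-5-iodo-2,3-dihydro-4H-pyran-4-one F4. Coupling of F4 with tributyl(phenylthio)stannane catalysed by Pd(PPh3)4 under neutral conditions returns to 15.

Step 4. Part of the allyl group may migrate to the other ortho position (C6''), and at 200 °C the ortho-allyl phenol may cyclise to a dihydrofuran. Fallback: from 2, bring in the allyl group by cross-coupling. Methoxymethylation of the 7-OH gives 2-(2,2-diphenyl-1,3-benzodioxol-5-yl)-5-hydroxy-7-(methoxymethoxy)-4H-chromen-4-one F5; benzylation gives 5-(benzyloxy)-2-(2,2-diphenyl-1,3-benzodioxol-5-yl)-7-(methoxymethoxy)-4H-chromen-4-one F6; iodination with N-iodosuccinimide, which in fully alkylated 5,7-dioxygenated flavones goes to C8'', gives 5-(benzyloxy)-2-(2,2-diphenyl-1,3-benzodioxol-5-yl)-8-iodo-7-(methoxymethoxy)-4H-chromen-4-one F7. Stille coupling of F7 with allyltributylstannane (Pd(PPh3)4) returns to 6.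

Step 7. The arylacetaldehyde 7 may be enolised by the basic Grignard reagent and then undergo self-aldol condensation, and above −40 °C the reagent may begin to add to the flavone carbonyl. Fallback: from 7, Pinnick oxidation (NaClO2, NaH2PO4, 2-methyl-2-butene) gives 2-Fl-acetic acid F8, and coupling with N,O-dimethylhydroxylamine gives N-methoxy-N-methyl-2-Fl-acetamide F9. HC≡CMgBr adds once to F9 and gives the ynone 9 directly, so step 8 is no longer needed.

## Further compounds

F1 | step 11 | (E)-(5R)-5-[4-(benzyloxy)phenyl]-4-Fl-5-hydroxy-1-methoxypent-1-en-3-one | CO/C=C/C(=O)C([C@@H](O)c1ccc(OCc2ccccc2)cc1)c1c(OCOC)cc(OCc2ccccc2)c2c(=O)cc(-c3ccc4OC(c5ccccc5)(c5ccccc5)Oc4c3)oc12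
F2 | step 15 | methyl 4-[6-(4-benzyloxyphenyl)-5-Fl-4-(trimethylsilyloxy)-5,6-dihydro-2H-pyran-2-yl]-3-oxobutanoate (ring centres C5 and C6 as in 14, C2 epimers) | C[Si](C)(C)OC1=CC(CC(=O)CC(=O)OC)O[C@@H](c2ccc(OCc3ccccc3)cc2)[C@@H]1c1c(OCOC)cc(OCc2ccccc2)c2c(=O)cc(-c3ccc4OC(c5ccccc5)(c5ccccc5)Oc4c3)oc12
F3 | step 15 | methyl 4-[(2R,3S)-2-(4-benzyloxyphenyl)-3-Fl-4-oxo-3,4-dihydro-2H-pyran-6-yl]-3-oxobutanoate | O=C1C=C(CC(=O)CC(=O)OC)O[C@@H](c2ccc(OCc3ccccc3)cc2)[C@@H]1c1c(OCOC)cc(OCc2ccccc2)c2c(=O)cc(-c3ccc4OC(c5ccccc5)(c5ccccc5)Oc4c3)oc12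
F4 | step 12 | (2R,3S)-2-[4-(benzyloxy)phenyl]-3-Fl-5-iodo-2,3-dihydro-4H-pyran-4-one | O=C1C(I)=CO[C@@H](c2ccc(OCc3ccccc3)cc2)[C@@H]1c1c(OCOC)cc(OCc2ccccc2)c2c(=O)cc(-c3ccc4OC(c5ccccc5)(c5ccccc5)Oc4c3)oc12
F5 | step 4 | 2-(2,2-diphenyl-1,3-benzodioxol-5-yl)-5-hydroxy-7-(methoxymethoxy)-4H-chromen-4-one | O=c1cc(-c2ccc3OC(c4ccccc4)(c4ccccc4)Oc3c2)oc2cc(OCOC)cc(O)c12
F6 | step 4 | 5-(benzyloxy)-2-(2,2-diphenyl-1,3-benzodioxol-5-yl)-7-(methoxymethoxy)-4H-chromen-4-one | O=c1cc(-c2ccc3OC(c4ccccc4)(c4ccccc4)Oc3c2)oc2cc(OCOC)cc(OCc3ccccc3)c12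
F7 | step 4 | 5-(benzyloxy)-2-(2,2-diphenyl-1,3-benzodioxol-5-yl)-8-iodo-7-(methoxymethoxy)-4H-chromen-4-one | O=c1cc(-c2ccc3OC(c4ccccc4)(c4ccccc4)Oc3c2)oc2c(I)c(OCOC)cc(OCc3ccccc3)c12
F8 | step 7 | 2-Fl-acetic acid | OC(=O)Cc1c(OCOC)cc(OCc2ccccc2)c2c(=O)cc(-c3ccc4OC(c5ccccc5)(c5ccccc5)Oc4c3)oc12
F9 | step 7 | N-methoxy-N-methyl-2-Fl-acetamide | CON(C)C(=O)Cc1c(OCOC)cc(OCc2ccccc2)c2c(=O)cc(-c3ccc4OC(c5ccccc5)(c5ccccc5)Oc4c3)oc12
A1 | alternative 1 | (E)-1-[2,4-bis(benzyloxy)-6-hydroxyphenyl]-3-[4-(benzyloxy)phenyl]-2-[5-(benzyloxy)-2-[3,4-bis(benzyloxy)phenyl]-7-(methoxymethoxy)-4-oxo-4H-chromen-8-yl]prop-2-en-1-one | O=C(c1c(O)cc(OCc2ccccc2)cc1OCc1ccccc1)/C(=C/c1ccc(OCc2ccccc2)cc1)c1c(OCOC)cc(OCc2ccccc2)c2c(=O)cc(-c3ccc(OCc4ccccc4)c(OCc4ccccc4)c3)oc12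
A2 | alternative 1 | (E)-3-[4-(benzyloxy)phenyl]-2-[5-(benzyloxy)-2-[3,4-bis(benzyloxy)phenyl]-7-(methoxymethoxy)-4-oxo-4H-chromen-8-yl]acrylic acid | OC(=O)/C(=C/c1ccc(OCc2ccccc2)cc1)c1c(OCOC)cc(OCc2ccccc2)c2c(=O)cc(-c3ccc(OCc4ccccc4)c(OCc4ccccc4)c3)oc12
A3 | alternative 1 | 3,5-bis(benzyloxy)benzyne | C1#CC(OCc2ccccc2)=CC(OCc2ccccc2)=C1
A4 | alternative 2 | (2R,3S)-5,7-bis(benzyloxy)-2-[4-(benzyloxy)phenyl]-3-[5-(benzyloxy)-2-[3,4-bis(benzyloxy)phenyl]-7-hydroxy-4-oxo-4H-chromen-8-yl]chroman-4-one | O=C1c2c(OCc3ccccc3)cc(OCc3ccccc3)cc2O[C@@H](c2ccc(OCc3ccccc3)cc2)[C@@H]1c1c(O)cc(OCc2ccccc2)c2c(=O)cc(-c3ccc(OCc4ccccc4)c(OCc4ccccc4)c3)oc12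
A5 | alternative 2 | (2R,3S)-5,7-bis(benzyloxy)-2-[4-(benzyloxy)phenyl]-3-[4-(benzyloxy)-2,6-dihydroxy-3-iodophenyl]chroman-4-one | O=C1c2c(OCc3ccccc3)cc(OCc3ccccc3)cc2O[C@@H](c2ccc(OCc3ccccc3)cc2)[C@@H]1c1c(O)cc(OCc2ccccc2)c(I)c1O
A6 | alternative 2 | 1,2-bis(benzyloxy)-4-ethynylbenzene | C#Cc1ccc(OCc2ccccc2)c(OCc2ccccc2)c1
A7 | alternative 2 | carbon monoxide | [C-]#[O+]
A8 | alternative 3 | (2R,3S)-5,7-bis[4-(benzyloxy)benzyloxy]-2-[4-(benzyloxy)phenyl]-3-[5-(benzyloxy)-2-[3,4-bis(benzyloxy)phenyl]-4-oxo-7-[(2,2,2-trichloroethoxy)sulfonyloxy]-4H-chromen-8-yl]chroman-4-one | O=C1c2c(OCc3ccc(OCc4ccccc4)cc3)cc(OCc3ccc(OCc4ccccc4)cc3)cc2O[C@@H](c2ccc(OCc3ccccc3)cc2)[C@@H]1c1c(OS(=O)(=O)OCC(Cl)(Cl)Cl)cc(OCc2ccccc2)c2c(=O)cc(-c3ccc(OCc4ccccc4)c(OCc4ccccc4)c3)oc12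
A9 | alternative 3 | 2-diazo-1-[2,4,6-tris[4-(benzyloxy)benzyloxy]phenyl]-2-[5-(benzyloxy)-2-[3,4-bis(benzyloxy)phenyl]-4-oxo-7-[(2,2,2-trichloroethoxy)sulfonyloxy]-4H-chromen-8-yl]ethan-1-one | [N-]=[N+]=C(C(=O)c1c(OCc2ccc(OCc3ccccc3)cc2)cc(OCc2ccc(OCc3ccccc3)cc2)cc1OCc1ccc(OCc2ccccc2)cc1)c1c(OS(=O)(=O)OCC(Cl)(Cl)Cl)cc(OCc2ccccc2)c2c(=O)cc(-c3ccc(OCc4ccccc4)c(OCc4ccccc4)c3)oc12
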